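# Proposed synthesis of (3R)-3-(5-hydroxy-2,2-dimethyl-2H-chromen-6-yl)-8-(3-methylbut-2-en-1-yl)chroman-7-ol (29)

## Analysis of the target

Target 29 is an isoflavan. Ring A (C4a, C5 to C8, C8a) and ring C (O1, C2, C3, C4) form a chroman, and C3 carries ring B (C1' to C6'). Ring B is fused at C3'/C4' to a 2,2-dimethyl-2H-pyran (ring D), so it is a 2,2-dimethyl-2H-chromen-5-ol bound through its C6. Ring A carries a hydroxyl at C7 and a prenyl group at C8, between O1 and that hydroxyl; ring B carries a hydroxyl at C2', ortho to C1'.

The only stereocentre is C3, of (R) configuration. It is a methine bonded to C1', C2 and C4, with no neighbouring stereocentre or heteroatom to relay chirality from. Once made it cannot epimerise, but any route that passes through a carbonyl group next to it could lose it.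

The sensitive groups are the prenyl alkene flanked by two phenolic oxygens (acid closes it to a dihydropyran), the styrene-type alkene of ring D, and the electron-rich phenols. They rule out catalytic hydrogenation as the way to C3 and strongly acidic deprotection. The difficulty is therefore to set an isolated benzylic centre enantioselectively, to secure two contiguously substituted arenes, and to close ring C through O1 while the 2'-hydroxyl, which could close a five-membered ring on the same carbon, is kept silent.

The strategy rests on one feature. With ring C opened at O1–C2, C3 bears ring B (C3–C1') and a methylene (C4) bound to C4a. A vinylboron ate complex gives this 1-aryl-2-arylethyl pattern in one catalytic step when one arene migrates from boron and the other is delivered as an electrophile, and the boron left on C3 is the handle for C2.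

## Retrosynthetic reasoning

**29 from 28 (carbamoyl C–O bond at O2').** The carbamate is removed last. It directs the metalation of ring B at C1', and it keeps O2' from competing with O1 when ring C is closed. The forward step only has to cleave a hindered aryl carbamate without touching two alkenes, which a hydride reagent can do.

**28 from 27 (O1–C2).** Ring C is opened at the alkyl C–O bond and not at C8a–O1. The forward reaction is then a neutral Mitsunobu displacement at a primary carbon by the C8a phenol. The alternative would be a metal-catalysed aryl etherification at a carbon flanked by the prenyl group. The C7 phenol cannot reach C2, so only a six-membered ring is possible in 27.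

**27 from 26 (the two acetal C–O bonds on ring A).** Both ring-A oxygens are carried as methoxymethyl ethers, which direct the metalations used to build that ring. They must leave under acid dilute enough to spare the prenyl group and ring D.

**26 from 25 and 25 from 23 (C2–O, then C2–C3).** The hydroxymethyl group on C3 is traced to a C–B bond. Oxidation of the primary boronic ester 25 gives the alcohol, and 25 is the one-carbon homologue of the secondary boronic ester 23. A Matteson insertion moves C3 from boron to the new carbon with retention, so the configuration fixed in 23 is that of the target.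

**23 from 19, 20 and 9 (C3–C1' and C4–C4a).** Both bonds are cut at once. The two carbons C3 and C4 come from vinylboronic pinacol ester 20, ring B from aryllithium 21 (made from carbamate 19), and ring A from triflate 9. This cut is preferred to C3–C4 (alkylation of an arylacetic acid derivative with an auxiliary) and to reduction of a C3–C4 alkene, because it needs no hydrogenation, passes through no enolisable centre, and sets C3 catalytically. The forward step must transfer ring B from boron to C3 with facial control while C4 is joined to C4a.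

**9 from 8, 8 from 5, 5 from 2 and 3, 2 from 1.** The triflate oxygen on C4a is traced through phenol 8 to a C–H bond next to a methoxymethoxy group in 5 (metalation, borylation, oxidation). The prenyl group of 5 is attached with bromide 3 at the carbon between the two acetal oxygens of 2, the most acidic position of protected resorcinol 1. The 1,2,3,4-substitution of ring A thus follows from two successive directed metalations on a symmetric arene.

**19 from 18, 18 from 13, 13 from 10 and 11.** Chromenol 18 is not taken from a resorcinol, where annulation with enal 11 favours the wrong regioisomer. It is taken from dione 10, whose annulation with 11 gives 13 with the oxygen fixed at C5, followed by dehydrogenation to the phenol. Carbamoylation gives 19.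

## Alternatives that were turned down

**Alternative 1: ring B built by a Danheiser benzannulation.**
- Disconnection: ring B is cut into a ketene unit and an alkyne. The diazo ketone A2, which already carries the finished chroman, would be irradiated with the silyloxyalkyne A3.
- Forward key step: Wolff rearrangement to a vinylketene, regioselective [2+2] addition to the ynol silyl ether, four-electron opening of the cyclobutenone and six-electron closure would give phenol A1.
- For: the 2'-hydroxyl, the 3'-prenyl and the 4'-silyloxy group fall into place without ambiguity, and no directing group has to be removed. On regiocontrol of ring B this plan is stronger than the chosen one.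
- Against: C3 is not made in the key step. It must be present in A2, where it sits at the γ-position of an enone and can be lost by vinylogous enolisation during preparation of the diazo ketone. A1 also lacks ring D: the 3'-prenyl group must be cyclised oxidatively onto O4' and not O2', in the presence of the second prenyl group on ring A. A2 and A3 each need several steps and A3 is fragile.
- Comparison: the chosen strategy takes the oxygen pattern of ring B from dione 10, uses the carbamate to control the site of bond formation, and creates C3 in the same step that joins the arenes.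

**Alternative 2: intramolecular vinylketene–ynol ether benzannulation closing rings A and C.**
- Disconnection: ring A is cut into the four carbons of a vinylketene and the two carbons of a tethered ynol ether.
- Forward key step: acid A5, converted into its acid chloride under neutral conditions and treated with an amine base, would give a vinylketene that adds to the ynol ether; opening and closure then give A4, with ring C closed because the tether runs through C4, C3, C2 and O1.
- For: two rings form in one step, the C7 hydroxyl appears free, the prenyl group is placed by the alkyne, and no phenols need to be distinguished for ring C. In ring-forming economy it is stronger than the chosen route.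
- Against: A5 is an acyclic precursor that needs its own asymmetric step for C3, a prenyl-substituted alkynyl ether that does not tolerate acid, and a ketene generation that must stay free of hydrogen chloride. The allyl ether at O2' must later be removed in a molecule holding a prenyl phenol. The step count to A5 would exceed that of the whole chosen route.
- Comparison: the chosen strategy uses robust arenes as building blocks and leaves stereocontrol to a catalyst in the bond-forming step.

**Alternative 3: aminocatalytic Friedel–Crafts, protonation and lactol cascade.**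
- Disconnection: C4–C4a and O1–C2, with C3 set by protonation.
- Forward key step: under a chiral primary amine salt, unprotected 2-prenylresorcinol A8 would add through C4 to the methylene of the 2-arylacrolein A7, the enamine would be protonated at C3, and the aldehyde would be trapped by the neighbouring phenol as lactol A6.
- For: it is the shortest plan, almost free of protecting groups and metals. In step economy it is clearly stronger than the chosen route.
- Against: C3 is created next to an aldehyde and an arene, the most easily epimerised position in the molecule, and it stays labile while iminium, enamine and open-chain aldehyde interconvert. A resorcinol is a weak carbon nucleophile that can also add through oxygen or react twice. A7 is prone to polymerisation. Reducing A6 to the chroman needs either acidic ionic hydrogenation, which the prenyl group and ring D do not tolerate, or ring opening back to the labile aldehyde.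
- Comparison: in the chosen strategy C3 is first a configurationally stable C–B centre and is then carried on by a stereospecific homologation, so the enantiomeric purity set in the key step is kept.

Key step: step 8

Assumption: atoms are labelled by isoflavan numbering (ring D is the dimethylpyran fused to ring B). Which enantiomer of the ligand gives (R)-23 is taken to be settled by a trial coupling; both are available, and the route is written with the one that gives (R)-23.

## Route

Step 1
Reactants: 1 resorcinol
Product: 2 1,3-bis(methoxymethoxy)benzene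
Conditions: NaH, MOMCl, DMF, 0 °C → rt
Reagents that add atoms: chloromethyl methyl ether, COCCl
Why: Williamson etherification of both phenoxides; the acetal ethers protect the oxygens and serve as directing groups for the two metalations that follow.

Step 2
Reactants: 2 1,3-bis(methoxymethoxy)benzene; 3 1-bromo-3-methylbut-2-ene (prenyl bromide)
Product: 5 1,3-bis(methoxymethoxy)-2-(3-methylbut-2-en-1-yl)benzene, via 2-lithio arene 4 (not isolated)
Conditions: n-BuLi, THF, 0 °C → rt; CuBr·SMe2 (10 mol%), 3, −78 °C → rt
Reagents that add atoms: none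
Why: Directed ortho-metalation removes the proton flanked by both acetal oxygens, and copper-catalysed allylic substitution should join the aryl carbon to the primary carbon of 3 rather than to its tertiary end.

Step 3
Reactants: 5 1,3-bis(methoxymethoxy)-2-(3-methylbut-2-en-1-yl)benzene
Product: 8 2,4-bis(methoxymethoxy)-3-(3-methylbut-2-en-1-yl)phenol, via aryllithium 6 (not isolated), via dimethyl arylboronate 7 (not isolated)
Conditions: s-BuLi, TMEDA, THF, −78 °C; B(OMe)3, −78 °C → rt; H2O2 (30% aq.), NaOH (aq.), 0 °C
Reagents that add atoms: hydrogen peroxide, OO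
Why: Directed ortho-metalation at the only ring position next to an acetal oxygen (C4 and C6 of 5 are equivalent), then borylation and oxidative aryl shift from boron to oxygen, should give the phenol; cold kinetic lithiation is meant to outrun removal of the benzylic, allylic protons, and basic peroxide spares the alkene and the acetals.

Step 4
Reactants: 8 2,4-bis(methoxymethoxy)-3-(3-methylbut-2-en-1-yl)phenol
Product: 9 2,4-bis(methoxymethoxy)-3-(3-methylbut-2-en-1-yl)phenyl trifluoromethanesulfonate
Conditions: Tf2O, pyridine, CH2Cl2, 0 °C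
Reagents that add atoms: trifluoromethanesulfonic anhydride, O=S(=O)(OS(=O)(=O)C(F)(F)F)C(F)(F)F
Why: O-sulfonylation of the phenol under buffered conditions, which the acetals tolerate, gives the halide-free electrophile needed for the key step.

Step 5
Reactants: 10 cyclohexane-1,3-dione; 11 3-methylbut-2-enal
Product: 13 2,2-dimethyl-7,8-dihydro-2H-chromen-5(6H)-one, via oxatriene 12 (not isolated)
Conditions: ethylenediammonium diacetate (10 mol%), MeOH, rt
Reagents that add atoms: none
Why: Knoevenagel condensation gives the 1-oxatriene, which closes ring D by a six-electron oxa-electrocyclisation (formal [3+3] annulation); the oxygen pattern of ring B is thereby fixed.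

Step 6
Reactants: 13 2,2-dimethyl-7,8-dihydro-2H-chromen-5(6H)-one
Product: 18 2,2-dimethyl-2H-chromen-5-ol, via lithium dienolate 14 (not isolated), via α-selenide 15 (not isolated), via selenoxide 16 (not isolated), via 8H-dienone 17 (not isolated)
Conditions: LiN(i-Pr)2, THF, −78 °C; PhSeCl, −78 °C; then AcOH, H2O2 (30% aq.), 0 °C → rt
Reagents that add atoms: none
Why: Kinetic deprotonation of the vinylogous ester at C6, selenenylation, oxidation and syn-elimination of the selenoxide toward C7 give the cross-conjugated dienone, which tautomerises to the phenol (aromatisation by selenoxide elimination).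

Step 7
Reactants: 18 2,2-dimethyl-2H-chromen-5-ol
Product: 19 2,2-dimethyl-2H-chromen-5-yl N,N-diethylcarbamate
Conditions: NaH, ClC(O)NEt2, THF, 0 °C → rt
Reagents that add atoms: N,N-diethylcarbamoyl chloride, CCN(CC)C(Cl)=O
Why: O-carbamoylation of the phenoxide installs the group that directs metalation to C6 of the chromene and later keeps O2' silent.

Step 8
Reactants: 19 2,2-dimethyl-2H-chromen-5-yl N,N-diethylcarbamate; 20 4,4,5,5-tetramethyl-2-vinyl-1,3,2-dioxaborolane; 9 2,4-bis(methoxymethoxy)-3-(3-methylbut-2-en-1-yl)phenyl trifluoromethanesulfonate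
Product: 23 6-[(1R)-2-[2,4-bis(methoxymethoxy)-3-(3-methylbut-2-en-1-yl)phenyl]-1-(4,4,5,5-tetramethyl-1,3,2-dioxaborolan-2-yl)ethyl]-2,2-dimethyl-2H-chromen-5-yl N,N-diethylcarbamate, via ring-B aryllithium 21 (not isolated), via vinylboron ate complex 22 (not isolated)
Conditions: s-BuLi, THF, −78 °C; 20, −78 → 0 °C; solvent exchange to fresh THF; Pd(OAc)2 (2 mol%), 1,1'-bis[bis(4-methoxy-3,5-dimethylphenyl)phosphino]-2,2'-bis[α-(dimethylamino)benzyl]ferrocene (Mandyphos type, the enantiomer giving (R)-23, 2.4 mol%), 9, 60 °C
Reagents that add atoms: none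
Why: Carbamate-directed ortho-lithiation at C6 of 19 gives 21, which adds to the boron of 20 to form ate complex 22. Zerovalent palladium inserts into the C–O bond of triflate 9 to give a cationic aryl complex of divalent palladium, which binds the vinyl group of 22. This π-activation triggers the 1,2-shift of ring B from boron to the α-carbon, anti to the metal (C3–C1'), while the β-carbon becomes bonded to palladium; reductive elimination then forms C4–C4a and returns zerovalent palladium. The closest known reaction type is the palladium-catalysed enantioselective conjunctive cross-coupling of aryl(vinyl)boron ate complexes with aryl triflates. No ring is closed. C3 is set by the chiral bisphosphine, which decides the alkene face that palladium activates during the shift. The step needs the conjunctive path to win over direct aryl transfer and β-hydride elimination, which the non-coordinating triflate counter-ion, the halide-free lithiation by deprotonation and the wide-bite-angle ligand are meant to secure. Holding 21 at −78 °C until it is trapped prevents the anionic ortho-Fries shift, and only the aryl group migrates because the pinacol oxygens do not.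

Step 9
Reactants: 23 6-[(1R)-2-[2,4-bis(methoxymethoxy)-3-(3-methylbut-2-en-1-yl)phenyl]-1-(4,4,5,5-tetramethyl-1,3,2-dioxaborolan-2-yl)ethyl]-2,2-dimethyl-2H-chromen-5-yl N,N-diethylcarbamate
Product: 25 6-[(2R)-1-[2,4-bis(methoxymethoxy)-3-(3-methylbut-2-en-1-yl)phenyl]-3-(4,4,5,5-tetramethyl-1,3,2-dioxaborolan-2-yl)propan-2-yl]-2,2-dimethyl-2H-chromen-5-yl N,N-diethylcarbamate, via chloromethyl ate complex 24 (not isolated)
Conditions: BrCH2Cl, n-BuLi, THF, −78 °C → rt
Reagents that add atoms: bromochloromethane, ClCBr
Why: Matteson homologation: the carbenoid made in the flask adds to boron, and on warming C3 migrates from boron to the CH2 carbon with loss of chloride and retention at C3, which creates the C2–C3 bond.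

Step 10
Reactants: 25 6-[(2R)-1-[2,4-bis(methoxymethoxy)-3-(3-methylbut-2-en-1-yl)phenyl]-3-(4,4,5,5-tetramethyl-1,3,2-dioxaborolan-2-yl)propan-2-yl]-2,2-dimethyl-2H-chromen-5-yl N,N-diethylcarbamate
Product: 26 6-[(2R)-1-[2,4-bis(methoxymethoxy)-3-(3-methylbut-2-en-1-yl)phenyl]-3-hydroxypropan-2-yl]-2,2-dimethyl-2H-chromen-5-yl N,N-diethylcarbamate
Conditions: NaBO3·4H2O, THF/H2O (1:1), rt
Reagents that add atoms: sodium perborate, [Na+].[Na+].O[B-]1(O)OO[B-](O)(O)OO1
Why: Mild oxidative cleavage of the primary C–B bond gives the alcohol; C3 is not involved, and the carbamate, acetals and both alkenes are stable to perborate.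

Step 11
Reactants: 26 6-[(2R)-1-[2,4-bis(methoxymethoxy)-3-(3-methylbut-2-en-1-yl)phenyl]-3-hydroxypropan-2-yl]-2,2-dimethyl-2H-chromen-5-yl N,N-diethylcarbamate
Product: 27 6-[(2R)-1-[2,4-dihydroxy-3-(3-methylbut-2-en-1-yl)phenyl]-3-hydroxypropan-2-yl]-2,2-dimethyl-2H-chromen-5-yl N,N-diethylcarbamate
Conditions: HCl (3 M aq.), MeOH, rt → 40 °C
Reagents that add atoms: none
Why: Acid-catalysed transacetalisation to methanol frees both ring-A phenols; acetal cleavage should be much faster than protonation of the prenyl or ring-D alkene in dilute acid, and the carbamate is inert.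

Step 12
Reactants: 27 6-[(2R)-1-[2,4-dihydroxy-3-(3-methylbut-2-en-1-yl)phenyl]-3-hydroxypropan-2-yl]-2,2-dimethyl-2H-chromen-5-yl N,N-diethylcarbamate
Product: 28 6-[(3R)-7-hydroxy-8-(3-methylbut-2-en-1-yl)-3,4-dihydro-2H-chromen-3-yl]-2,2-dimethyl-2H-chromen-5-yl N,N-diethylcarbamate
Conditions: PPh3, DIAD, THF, 0 °C → rt
Reagents that add atoms: none
Why: Intramolecular Mitsunobu etherification: the C8a phenol displaces the activated primary oxygen in a 6-exo-tet closure of ring C; the C7 phenol cannot reach C2, O2' is blocked, and C3 is untouched.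

Step 13
Reactants: 28 6-[(3R)-7-hydroxy-8-(3-methylbut-2-en-1-yl)-3,4-dihydro-2H-chromen-3-yl]-2,2-dimethyl-2H-chromen-5-yl N,N-diethylcarbamate
Product: 29 (3R)-3-(5-hydroxy-2,2-dimethyl-2H-chromen-6-yl)-8-(3-methylbut-2-en-1-yl)-3,4-dihydro-2H-chromen-7-ol
Conditions: LiAlH4, THF, 0 °C → reflux; aq. potassium sodium tartrate work-up
Reagents that add atoms: none
Why: Hydride attack at the carbamate carbonyl expels the phenoxide (reductive cleavage of an aryl carbamate); isolated and styrene-type alkenes are inert to the reagent, and C3 has no acidic hydrogen.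

## Compound list

1 | resorcinol | Oc1cccc(O)c1 | starting material
2 | 1,3-bis(methoxymethoxy)benzene | COCOc1cccc(OCOC)c1 | intermediate
3 | 1-bromo-3-methylbut-2-ene | CC(C)=CCBr | starting material
4 | [2,6-bis(methoxymethoxy)phenyl]lithium | [Li]c1c(OCOC)cccc1OCOC | intermediate
5 | 1,3-bis(methoxymethoxy)-2-(3-methylbut-2-en-1-yl)benzene | CC(C)=CCc1c(OCOC)cccc1OCOC | intermediate
6 | [2,4-bis(methoxymethoxy)-3-(3-methylbut-2-en-1-yl)phenyl]lithium | [Li]c1ccc(OCOC)c(CC=C(C)C)c1OCOC | intermediate
7 | dimethyl [2,4-bis(methoxymethoxy)-3-(3-methylbut-2-en-1-yl)phenyl]boronate | COB(OC)c1ccc(OCOC)c(CC=C(C)C)c1OCOC | intermediate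
8 | 2,4-bis(methoxymethoxy)-3-(3-methylbut-2-en-1-yl)phenol | CC(C)=CCc1c(OCOC)ccc(O)c1OCOC | intermediate
9 | 2,4-bis(methoxymethoxy)-3-(3-methylbut-2-en-1-yl)phenyl trifluoromethanesulfonate | CC(C)=CCc1c(OCOC)ccc(OS(=O)(=O)C(F)(F)F)c1OCOC | intermediate
10 | cyclohexane-1,3-dione | O=C1CCCC(=O)C1 | starting material
11 | 3-methylbut-2-enal | CC(C)=CC=O | starting material
12 | 2-(3-methylbut-2-en-1-ylidene)cyclohexane-1,3-dione | CC(C)=CC=C1C(=O)CCCC1=O | intermediate
13 | 2,2-dimethyl-7,8-dihydro-2H-chromen-5(6H)-one | CC1(C)C=CC2=C(CCCC2=O)O1 | intermediate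
14 | lithium 2,2-dimethyl-7,8-dihydro-2H-chromen-5-olate | [Li]OC1=CCCC2=C1C=CC(C)(C)O2 | intermediate
15 | 2,2-dimethyl-6-(phenylselanyl)-7,8-dihydro-2H-chromen-5(6H)-one (racemic) | O=C1C([Se]c2ccccc2)CCC2=C1C=CC(C)(C)O2 | intermediate
16 | 2,2-dimethyl-6-(phenylseleninyl)-7,8-dihydro-2H-chromen-5(6H)-one (stereoisomer mixture) | O=C1C([Se](=O)c2ccccc2)CCC2=C1C=CC(C)(C)O2 | intermediate
17 | 2,2-dimethyl-2H-chromen-5(8H)-one | O=C1C=CCC2=C1C=CC(C)(C)O2 | intermediate
18 | 2,2-dimethyl-2H-chromen-5-ol | Oc1cccc2c1C=CC(C)(C)O2 | intermediate
19 | 2,2-dimethyl-2H-chromen-5-yl N,N-diethylcarbamate | CCN(CC)C(=O)Oc1cccc2c1C=CC(C)(C)O2 | intermediate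
20 | 4,4,5,5-tetramethyl-2-vinyl-1,3,2-dioxaborolane | C=CB1OC(C)(C)C(C)(C)O1 | starting material
21 | [5-(diethylcarbamoyloxy)-2,2-dimethyl-2H-chromen-6-yl]lithium | [Li]c1ccc2c(c1OC(=O)N(CC)CC)C=CC(C)(C)O2 | intermediate
22 | lithium [5-(diethylcarbamoyloxy)-2,2-dimethyl-2H-chromen-6-yl](ethenyl)(pinacolato)borate | [Li+].C=C[B-]1(OC(C)(C)C(C)(C)O1)c1ccc2c(c1OC(=O)N(CC)CC)C=CC(C)(C)O2 | intermediate
23 | 6-[(1R)-2-[2,4-bis(methoxymethoxy)-3-(3-methylbut-2-en-1-yl)phenyl]-1-(4,4,5,5-tetramethyl-1,3,2-dioxaborolan-2-yl)ethyl]-2,2-dimethyl-2H-chromen-5-yl N,N-diethylcarbamate | CC(C)=CCc1c(OCOC)ccc(C[C@@H](B2OC(C)(C)C(C)(C)O2)c2ccc3c(c2OC(=O)N(CC)CC)C=CC(C)(C)O3)c1OCOC | intermediate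
24 | lithium (chloromethyl) ate complex of 23 at boron, (1R) | [Li+].CC(C)=CCc1c(OCOC)ccc(C[C@@H]([B-]2(CCl)OC(C)(C)C(C)(C)O2)c2ccc3c(c2OC(=O)N(CC)CC)C=CC(C)(C)O3)c1OCOC | intermediate
25 | 6-[(2R)-1-[2,4-bis(methoxymethoxy)-3-(3-methylbut-2-en-1-yl)phenyl]-3-(4,4,5,5-tetramethyl-1,3,2-dioxaborolan-2-yl)propan-2-yl]-2,2-dimethyl-2H-chromen-5-yl N,N-diethylcarbamate | CC(C)=CCc1c(OCOC)ccc(C[C@@H](CB2OC(C)(C)C(C)(C)O2)c2ccc3c(c2OC(=O)N(CC)CC)C=CC(C)(C)O3)c1OCOC | intermediate
26 | 6-[(2R)-1-[2,4-bis(methoxymethoxy)-3-(3-methylbut-2-en-1-yl)phenyl]-3-hydroxypropan-2-yl]-2,2-dimethyl-2H-chromen-5-yl N,N-diethylcarbamate | CC(C)=CCc1c(OCOC)ccc(C[C@@H](CO)c2ccc3c(c2OC(=O)N(CC)CC)C=CC(C)(C)O3)c1OCOC | intermediate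
27 | 6-[(2R)-1-[2,4-dihydroxy-3-(3-methylbut-2-en-1-yl)phenyl]-3-hydroxypropan-2-yl]-2,2-dimethyl-2H-chromen-5-yl N,N-diethylcarbamate | CC(C)=CCc1c(O)ccc(C[C@@H](CO)c2ccc3c(c2OC(=O)N(CC)CC)C=CC(C)(C)O3)c1O | intermediate
28 | 6-[(3R)-7-hydroxy-8-(3-methylbut-2-en-1-yl)-3,4-dihydro-2H-chromen-3-yl]-2,2-dimethyl-2H-chromen-5-yl N,N-diethylcarbamate | CC(C)=CCc1c(O)ccc2c1OC[C@@H](c1ccc3c(c1OC(=O)N(CC)CC)C=CC(C)(C)O3)C2 | intermediate
29 | (3R)-3-(5-hydroxy-2,2-dimethyl-2H-chromen-6-yl)-8-(3-methylbut-2-en-1-yl)-3,4-dihydro-2H-chromen-7-ol | CC(C)=CCc1c(O)ccc2c1OC[C@@H](c1ccc3c(c1O)C=CC(C)(C)O3)C2 | target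

## Step count and least certain steps

Total step count: 13. Longest linear sequence: 10 steps (steps 1 to 4, then 8 to 13); the ring-B branch (steps 5 to 7) joins at step 8.

**Step 8 (key step).**
- What may go wrong: anionic ortho-Fries migration of the carbamoyl group if 21 warms before it is trapped; slow oxidative addition into the electron-rich, ortho-substituted triflate, which leaves time for direct aryl transfer to palladium or for β-hydride elimination after the metallate shift; weaker facial control because the migrating arene is ortho-substituted and carries a donor group.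
- Fallback (sets out from 5 by way of 6 and from 19 by way of 21, returns at 23): the same C3–C1' bond is made by a stoichiometric lithiation–borylation with reagent control.
  - Aryllithium 6 is trapped with oxirane to give 2-[2,4-bis(methoxymethoxy)-3-(3-methylbut-2-en-1-yl)phenyl]ethan-1-ol F1, which is converted with N,N-diisopropylcarbamoyl chloride and NaH into 2-[2,4-bis(methoxymethoxy)-3-(3-methylbut-2-en-1-yl)phenyl]ethyl N,N-diisopropylcarbamate F2.
  - Aryllithium 21 is quenched with 2-isopropoxy-4,4,5,5-tetramethyl-1,3,2-dioxaborolane to give 2,2-dimethyl-6-(4,4,5,5-tetramethyl-1,3,2-dioxaborolan-2-yl)-2H-chromen-5-yl N,N-diethylcarbamate F3.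
  - Deprotonation of F2 with s-BuLi and (−)-sparteine in Et2O at −78 °C should give the (S)-configured (1S)-2-[2,4-bis(methoxymethoxy)-3-(3-methylbut-2-en-1-yl)phenyl]-1-(diisopropylcarbamoyloxy)ethyllithium F4.
  - F4 adds to F3 with retention to give the lithium (1S)-[2-aryl-1-(diisopropylcarbamoyloxy)ethyl](chromenyl)(pinacolato)borate F5. On warming (MgBr2·OEt2 if needed) ring B shifts from boron to carbon with inversion and loss of the carbamate, giving (R)-23.

**Step 3.**
- What may go wrong: deprotonation at the benzylic, allylic methylene of the prenyl group, which both acetal oxygens also flank, or migration of the ring anion to that site on warming, giving side-chain functionalisation.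
- Fallback (sets out from 2, returns at 8): the oxygen is installed before the prenyl group, so that no prenylated arene meets a strong base.
  - NBS brominates 2 to 1-bromo-2,4-bis(methoxymethoxy)benzene F6.
  - Bromine–lithium exchange (n-BuLi, −78 °C), B(OMe)3 and H2O2/NaOH give 2,4-bis(methoxymethoxy)phenol F7.
  - Silylation (i-Pr3SiCl, imidazole) gives [2,4-bis(methoxymethoxy)phenoxy]triisopropylsilane F8.
  - Lithiation between the two acetal oxygens (n-BuLi) and copper-catalysed reaction with 3 give [2,4-bis(methoxymethoxy)-3-(3-methylbut-2-en-1-yl)phenoxy]triisopropylsilane F9.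
  - Bu4NF removes the silyl group to give 8.

**Step 9.**
- What may go wrong: slow or reversible ate-complex formation at the hindered secondary benzylic boron next to the ortho carbamate, so that the short-lived carbenoid decomposes first and conversion stays incomplete; a second insertion into the less hindered product.
- Fallback (sets out from 23, returns at 25): a two-stage homologation with a longer-lived carbenoid. (Dichloromethyl)lithium, made in the presence of 23 from CH2Cl2 and LiN(i-Pr)2 at −78 °C with ZnCl2 to promote migration, gives 6-[(2R)-1-[2,4-bis(methoxymethoxy)-3-(3-methylbut-2-en-1-yl)phenyl]-3-chloro-3-(4,4,5,5-tetramethyl-1,3,2-dioxaborolan-2-yl)propan-2-yl]-2,2-dimethyl-2H-chromen-5-yl N,N-diethylcarbamate F10 (epimers at the chlorinated carbon). LiBHEt3 then adds hydride to boron, and the 1,2-hydride shift displaces chloride to give 25.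

**Step 11.**
- What may go wrong: acid-induced cyclisation of the prenyl group onto one of the two freshly freed neighbouring phenols, or addition of methanol across the ring-D alkene, if acetal cleavage is not much faster than alkene protonation.
- Fallback (sets out from 26, returns at 27): the acetals are exchanged for silyl groups under buffered, aprotic conditions instead of being solvolysed. Me3SiOTf with 2,2'-bipyridyl in MeCN at 0 °C should convert both aryl acetals (and the alcohol) into silyl ethers, giving 6-[(2R)-1-[3-(3-methylbut-2-en-1-yl)-2,4-bis(trimethylsilyloxy)phenyl]-3-(trimethylsilyloxy)propan-2-yl]-2,2-dimethyl-2H-chromen-5-yl N,N-diethylcarbamate F11. K2CO3 in MeOH then removes the silyl groups to give 27.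

## Further compounds

F1 | step 8 | 2-[2,4-bis(methoxymethoxy)-3-(3-methylbut-2-en-1-yl)phenyl]ethan-1-ol | CC(C)=CCc1c(OCOC)ccc(CCO)c1OCOC
F2 | step 8 | 2-[2,4-bis(methoxymethoxy)-3-(3-methylbut-2-en-1-yl)phenyl]ethyl N,N-diisopropylcarbamate | CC(C)=CCc1c(OCOC)ccc(CCOC(=O)N(C(C)C)C(C)C)c1OCOC
F3 | step 8 | 2,2-dimethyl-6-(4,4,5,5-tetramethyl-1,3,2-dioxaborolan-2-yl)-2H-chromen-5-yl N,N-diethylcarbamate | CCN(CC)C(=O)Oc1c(B2OC(C)(C)C(C)(C)O2)ccc2c1C=CC(C)(C)O2
F4 | step 8 | (1S)-2-[2,4-bis(methoxymethoxy)-3-(3-methylbut-2-en-1-yl)phenyl]-1-(diisopropylcarbamoyloxy)ethyllithium (as its (−)-sparteine complex) | CC(C)=CCc1c(OCOC)ccc(C[C@H]([Li])OC(=O)N(C(C)C)C(C)C)c1OCOC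
F5 | step 8 | lithium [(1S)-2-[2,4-bis(methoxymethoxy)-3-(3-methylbut-2-en-1-yl)phenyl]-1-(diisopropylcarbamoyloxy)ethyl][5-(diethylcarbamoyloxy)-2,2-dimethyl-2H-chromen-6-yl](pinacolato)borate | [Li+].CC(C)=CCc1c(OCOC)ccc(C[C@H]([B-]2(OC(C)(C)C(C)(C)O2)c2ccc3c(c2OC(=O)N(CC)CC)C=CC(C)(C)O3)OC(=O)N(C(C)C)C(C)C)c1OCOC
F6 | step 3 | 1-bromo-2,4-bis(methoxymethoxy)benzene | COCOc1ccc(Br)c(OCOC)c1
F7 | step 3 | 2,4-bis(methoxymethoxy)phenol | COCOc1ccc(O)c(OCOC)c1
F8 | step 3 | [2,4-bis(methoxymethoxy)phenoxy]triisopropylsilane | COCOc1ccc(O[Si](C(C)C)(C(C)C)C(C)C)c(OCOC)c1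
F9 | step 3 | [2,4-bis(methoxymethoxy)-3-(3-methylbut-2-en-1-yl)phenoxy]triisopropylsilane | CC(C)=CCc1c(OCOC)ccc(O[Si](C(C)C)(C(C)C)C(C)C)c1OCOC
F10 | step 9 | 6-[(2R)-1-[2,4-bis(methoxymethoxy)-3-(3-methylbut-2-en-1-yl)phenyl]-3-chloro-3-(4,4,5,5-tetramethyl-1,3,2-dioxaborolan-2-yl)propan-2-yl]-2,2-dimethyl-2H-chromen-5-yl N,N-diethylcarbamate (epimers at C3 of the propyl chain) | CC(C)=CCc1c(OCOC)ccc(C[C@@H](C(Cl)B2OC(C)(C)C(C)(C)O2)c2ccc3c(c2OC(=O)N(CC)CC)C=CC(C)(C)O3)c1OCOC
F11 | step 11 | 6-[(2R)-1-[3-(3-methylbut-2-en-1-yl)-2,4-bis(trimethylsilyloxy)phenyl]-3-(trimethylsilyloxy)propan-2-yl]-2,2-dimethyl-2H-chromen-5-yl N,N-diethylcarbamate | CC(C)=CCc1c(O[Si](C)(C)C)ccc(C[C@@H](CO[Si](C)(C)C)c2ccc3c(c2OC(=O)N(CC)CC)C=CC(C)(C)O3)c1O[Si](C)(C)C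
A1 | alternative 1 | (3R)-3-[2-hydroxy-3-(3-methylbut-2-en-1-yl)-4-(triisopropylsilyloxy)phenyl]-8-(3-methylbut-2-en-1-yl)chroman-7-yl pivalate | CC(C)=CCc1c(OC(=O)C(C)(C)C)ccc2c1OC[C@@H](c1ccc(O[Si](C(C)C)(C(C)C)C(C)C)c(CC=C(C)C)c1O)C2
A2 | alternative 1 | (E)-1-diazo-4-[(3R)-8-(3-methylbut-2-en-1-yl)-7-(pivaloyloxy)chroman-3-yl]but-3-en-2-one | CC(C)=CCc1c(OC(=O)C(C)(C)C)ccc2c1OC[C@@H](/C=C/C(=O)C=[N+]=[N-])C2
A3 | alternative 1 | triisopropyl[(5-methylhex-4-en-1-yn-1-yl)oxy]silane | CC(C)=CCC#CO[Si](C(C)C)(C(C)C)C(C)C
A4 | alternative 2 | (3R)-3-[5-(allyloxy)-2,2-dimethyl-2H-chromen-6-yl]-8-(3-methylbut-2-en-1-yl)chroman-7-ol | CC(C)=CCc1c(O)ccc2c1OC[C@@H](c1ccc3c(c1OCC=C)C=CC(C)(C)O3)C2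
A5 | alternative 2 | (4R)-4-[5-(allyloxy)-2,2-dimethyl-2H-chromen-6-yl]-2-ethenyl-5-[(5-methylhex-4-en-1-yn-1-yl)oxy]pentanoic acid (either C2 epimer) | OC(=O)C(C=C)C[C@@H](COC#CCC=C(C)C)c1ccc2c(c1OCC=C)C=CC(C)(C)O2
A6 | alternative 3 | (3R)-3-[5-(tert-butyldimethylsilyloxy)-2,2-dimethyl-2H-chromen-6-yl]-8-(3-methylbut-2-en-1-yl)chromane-2,7-diol (anomers at C2) | CC(C)=CCc1c(O)ccc2c1OC(O)[C@@H](c1ccc3c(c1O[Si](C)(C)C(C)(C)C)C=CC(C)(C)O3)C2
A7 | alternative 3 | 2-[5-(tert-butyldimethylsilyloxy)-2,2-dimethyl-2H-chromen-6-yl]prop-2-enal | C=C(C=O)c1ccc2c(c1O[Si](C)(C)C(C)(C)C)C=CC(C)(C)O2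
A8 | alternative 3 | 2-(3-methylbut-2-en-1-yl)benzene-1,3-diol | CC(C)=CCc1c(O)cccc1O
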